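**Plan**
- Retrosynthesis: the six O-acetyl groups are cut first, then the C4–vinyl bond of the stilbene (Mizoroki–Heck), then C2–C3 of the dihydrobenzofuran (carbene C–H insertion), then the C3=N2/C3=O group, the C3–aryl bond (Grignard) and the O1–CH2 ether bond.
- Forward: ring A aldehyde → benzyl ether → diaryl ketone → hydrazone → diaryldiazomethane; the dihydrofuran ring (O1, C2, C3, C3a, C7a) is closed by 1,5 C–H insertion; then epimerisation/demethylation, acetylation, Heck coupling, deacetylation.
- Enabling feature: C3 is a diarylmethine between ring A and the resorcinol ring, so it is accessible as a donor/donor carbene from a benzophenone; the ether CH2 on O1 (future C2) lies 1,5 to it and is made hydridic by O1 and the electron-rich catechol-derived ring.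
- Stereochemistry: C3 (S) comes from the chiral dirhodium carboxylate in the insertion, which gives the cis (2R,3S) ring; C2 is then turned to S by thermodynamically controlled epimerisation through reversible C2–O1 ionisation (trans); the E alkene comes from the Heck reaction.
- Order: the phenols are freed before the stilbene is built, because the acid-labile stilbene next to the resorcinol ring would not survive ether cleavage; bromine at C4 is carried through the key step because an alkene or ester there would trap the carbene.

Key step: step 6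

Assumption (chemistry): the enantiomer of Rh2(PTAD)4 (PTAD = (1-adamantyl)(phthalimido)acetate) that delivers the 3S series on this substrate is the one used; the first run shows the sense of induction.

**Step 1**
Reactants: 1 2-bromo-4,6-dimethoxybenzaldehyde
Product: 2 2-bromo-6-hydroxy-4-methoxybenzaldehyde
Conditions: BCl3 (1.2 equiv), CH2Cl2, −78 °C → rt; H2O
Reagents that add atoms: none
Why: Chelation-controlled ether cleavage: BCl3 bridges the formyl oxygen and the adjacent 6-methoxy oxygen in a six-membered chelate, so chloride dealkylates only the methoxy group ortho to the aldehyde and the 4-methoxy group should stay.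

**Step 2**
Reactants: 2 2-bromo-6-hydroxy-4-methoxybenzaldehyde; 3 3,4-dimethoxybenzyl chloride
Product: 4 2-bromo-6-[(3,4-dimethoxyphenyl)methoxy]-4-methoxybenzaldehyde
Conditions: K2CO3, NaI (cat.), DMF, 60 °C
Reagents that add atoms: none
Why: Williamson ether synthesis: the phenoxide displaces the activated benzylic chloride (iodide catalysis), which installs O1–C2 and the CH2 group that the carbene will later insert into.

**Step 3**
Reactants: 4 2-bromo-6-[(3,4-dimethoxyphenyl)methoxy]-4-methoxybenzaldehyde; 5 3,5-dimethoxyphenylmagnesium chloride (commercial solution in THF)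
Product: 6 rac-{2-bromo-6-[(3,4-dimethoxyphenyl)methoxy]-4-methoxyphenyl}(3,5-dimethoxyphenyl)methanol
Conditions: THF, −20 °C → rt; aq. NH4Cl
Reagents that add atoms: none
Why: Grignard 1,2-addition to the aldehyde forms the C3–aryl bond; an aryl Grignard reagent does not exchange with the aryl bromide at this temperature, and the carbinol stereocentre is of no consequence because it is oxidised next.

**Step 4**
Reactants: 6 rac-{2-bromo-6-[(3,4-dimethoxyphenyl)methoxy]-4-methoxyphenyl}(3,5-dimethoxyphenyl)methanol
Product: 7 {2-bromo-6-[(3,4-dimethoxyphenyl)methoxy]-4-methoxyphenyl}(3,5-dimethoxyphenyl)methanone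
Conditions: Dess–Martin periodinane, CH2Cl2, rt
Reagents that add atoms: none
Why: Dess–Martin oxidation of the secondary diaryl carbinol to the benzophenone under neutral conditions should spare the benzyl ether and the aryl bromide.

**Step 5**
Reactants: 7 {2-bromo-6-[(3,4-dimethoxyphenyl)methoxy]-4-methoxyphenyl}(3,5-dimethoxyphenyl)methanone
Product: 8 1-bromo-2-[hydrazinylidene(3,5-dimethoxyphenyl)methyl]-3-[(3,4-dimethoxyphenyl)methoxy]-5-methoxybenzene (hydrazone of 7, E/Z mixture)
Conditions: N2H4 (anhydrous, 10 equiv), AcOH (cat.), EtOH, sealed tube, 110 °C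
Reagents that add atoms: hydrazine, NN
Why: Acid-catalysed hydrazone formation on a non-enolisable diaryl ketone; the forcing temperature answers the two ortho substituents, the large excess of hydrazine suppresses azine formation, and both hydrazone isomers lead to the same diazo compound.

**Step 6**
Reactants: 8 hydrazone of 7
Product: 10 (2R,3S)-4-bromo-2-(3,4-dimethoxyphenyl)-3-(3,5-dimethoxyphenyl)-6-methoxy-2,3-dihydro-1-benzofuran (cis), via diaryldiazomethane 9 (not isolated)
Conditions: MnO2 (8 equiv), CH2Cl2, 0 °C → rt, filter; filtrate added slowly to Rh2(PTAD)4 (1 mol %; catalyst enantiomer chosen for (2R,3S)-10), CH2Cl2, −20 °C → rt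
Reagents that add atoms: none
Why: MnO2 dehydrogenates the hydrazone to the diaryldiazomethane 9, from which the dirhodium tetracarboxylate expels N2 to give a donor/donor divalent-rhodium carbene at C3; this inserts into a C–H bond of the ether CH2 on O1 through a three-centre, hydride-transfer-like transition state and so forms C2–C3. The closest known reaction type is the enantioselective intramolecular C–H insertion of donor/donor rhodium carbenes into benzylic ether C–H bonds, which gives 2,3-disubstituted 2,3-dihydrobenzofurans. The one ring closed is the five-membered dihydrofuran ring (O1, C2, C3, C3a, C7a), by 1,5 C–H insertion, the CH2 on O1 being the only C–H-bearing carbon held 1,5 to the carbene carbon. Both stereocentres arise in this event: the cis relationship is the kinetic outcome of the compact insertion transition state that is general for this catalyst class, and the absolute configuration at C3 is set by the chiral pocket of the four PTAD ligands (catalyst control), C2 being corrected in step 7. The step needs chemoselectivity for this insertion over azine formation, arene cyclopropanation and ylide formation; this is secured by the low electrophilicity of a carbene with two donor aryl groups, by the hydridic C–H bonds alpha to O1 and benzylic to the dimethoxyphenyl ring, by the absence of ortho substituents on the resorcinol ring, by an inert bromine atom at C4 in place of an alkene or ester, and by slow addition of 9 to the catalyst.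

**Step 7**
Reactants: 10 (2R,3S)-4-bromo-2-(3,4-dimethoxyphenyl)-3-(3,5-dimethoxyphenyl)-6-methoxy-2,3-dihydro-1-benzofuran
Product: 12 4-[(2S,3S)-4-bromo-3-(3,5-dihydroxyphenyl)-6-hydroxy-2,3-dihydro-1-benzofuran-2-yl]benzene-1,2-diol, via trans-pentamethyl ether 11 (not isolated)
Conditions: BBr3 (8 equiv), CH2Cl2, −78 °C → rt; H2O, 0 °C
Reagents that add atoms: none
Why: Lewis-acid epimerisation followed by aryl methyl ether cleavage: BBr3 should first ionise C2–O1 reversibly (the benzylic cation is stabilised by the para oxygen of the C2 aryl ring) and reclosure gives the thermodynamically preferred trans ring while C3 lies outside the ionising system and keeps its configuration; on warming the five methyl ethers are cleaved, and with no alkene yet in the molecule the acid has nothing else to attack.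

**Step 8**
Reactants: 12 4-[(2S,3S)-4-bromo-3-(3,5-dihydroxyphenyl)-6-hydroxy-2,3-dihydro-1-benzofuran-2-yl]benzene-1,2-diol
Product: 13 4-[(2S,3S)-6-acetoxy-4-bromo-3-(3,5-diacetoxyphenyl)-2,3-dihydro-1-benzofuran-2-yl]-1,2-phenylene diacetate
Conditions: Ac2O, pyridine, DMAP (cat.), CH2Cl2, 0 °C → rt
Reagents that add atoms: acetic anhydride, CC(=O)OC(C)=O
Why: DMAP-catalysed O-acetylation of all five phenols should give an oxidation-stable bromide that tolerates palladium catalysis and can be unmasked later without acid.

**Step 9**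
Reactants: 13 pentaacetate bromide; 14 4-ethenylphenyl acetate (4-acetoxystyrene)
Product: 15 scirpusin A hexaacetate, 4-[(2S,3S)-6-acetoxy-4-[(E)-2-(4-acetoxyphenyl)ethenyl]-3-(3,5-diacetoxyphenyl)-2,3-dihydro-1-benzofuran-2-yl]-1,2-phenylene diacetate
Conditions: Pd(P(t-Bu)3)2 (5 mol %), Cy2NMe, 1,4-dioxane, 90 °C
Reagents that add atoms: none
Why: Mizoroki–Heck reaction: oxidative addition of the zerovalent palladium complex into C4–Br, syn-carbopalladation at the terminal alkene carbon and syn-β-hydride elimination should give the (E)-stilbene; the bulky electron-rich phosphine serves the hindered bromide and the tertiary amine base leaves the aryl acetates alone.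

**Step 10**
Reactants: 15 scirpusin A hexaacetate
Product: 16 scirpusin A, 4-[(2S,3S)-3-(3,5-dihydroxyphenyl)-6-hydroxy-4-[(E)-2-(4-hydroxyphenyl)ethenyl]-2,3-dihydro-1-benzofuran-2-yl]benzene-1,2-diol
Conditions: K2CO3 (cat.), MeOH/THF (degassed), 0 °C → rt; Amberlite IR-120 (H+ form)
Reagents that add atoms: none
Why: Base-catalysed transesterification (methanolysis) of the six aryl acetates is mild and non-acidic, so the stilbene next to the resorcinol ring should not cyclise and C2 and C3 are untouched; exclusion of air protects the catechol.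

**Compound list**
1 | 2-bromo-4,6-dimethoxybenzaldehyde | COc1cc(Br)c(C=O)c(OC)c1 | starting material
2 | 2-bromo-6-hydroxy-4-methoxybenzaldehyde | COc1cc(Br)c(C=O)c(O)c1 | intermediate
3 | 3,4-dimethoxybenzyl chloride | COc1ccc(CCl)cc1OC | starting material
4 | 2-bromo-6-[(3,4-dimethoxyphenyl)methoxy]-4-methoxybenzaldehyde | COc1cc(Br)c(C=O)c(OCc2ccc(OC)c(OC)c2)c1 | intermediate
5 | 3,5-dimethoxyphenylmagnesium chloride | COc1cc(OC)cc([Mg]Cl)c1 | starting material
6 | rac-{2-bromo-6-[(3,4-dimethoxyphenyl)methoxy]-4-methoxyphenyl}(3,5-dimethoxyphenyl)methanol | COc1cc(Br)c(C(O)c2cc(OC)cc(OC)c2)c(OCc2ccc(OC)c(OC)c2)c1 | intermediate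
7 | {2-bromo-6-[(3,4-dimethoxyphenyl)methoxy]-4-methoxyphenyl}(3,5-dimethoxyphenyl)methanone | COc1cc(Br)c(C(=O)c2cc(OC)cc(OC)c2)c(OCc2ccc(OC)c(OC)c2)c1 | intermediate
8 | hydrazone of 7 (E/Z mixture) | COc1cc(Br)c(C(=NN)c2cc(OC)cc(OC)c2)c(OCc2ccc(OC)c(OC)c2)c1 | intermediate
9 | 1-bromo-2-[diazo(3,5-dimethoxyphenyl)methyl]-3-[(3,4-dimethoxyphenyl)methoxy]-5-methoxybenzene (not isolated) | COc1cc(Br)c(C(=[N+]=[N-])c2cc(OC)cc(OC)c2)c(OCc2ccc(OC)c(OC)c2)c1 | intermediate
10 | (2R,3S)-4-bromo-2-(3,4-dimethoxyphenyl)-3-(3,5-dimethoxyphenyl)-6-methoxy-2,3-dihydro-1-benzofuran (cis) | Brc1cc(OC)cc2c1[C@H](c1cc(OC)cc(OC)c1)[C@H](c1ccc(OC)c(OC)c1)O2 | intermediate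
11 | (2S,3S)-4-bromo-2-(3,4-dimethoxyphenyl)-3-(3,5-dimethoxyphenyl)-6-methoxy-2,3-dihydro-1-benzofuran (trans; not isolated) | Brc1cc(OC)cc2c1[C@H](c1cc(OC)cc(OC)c1)[C@@H](c1ccc(OC)c(OC)c1)O2 | intermediate
12 | 4-[(2S,3S)-4-bromo-3-(3,5-dihydroxyphenyl)-6-hydroxy-2,3-dihydro-1-benzofuran-2-yl]benzene-1,2-diol | Brc1cc(O)cc2c1[C@H](c1cc(O)cc(O)c1)[C@@H](c1ccc(O)c(O)c1)O2 | intermediate
13 | 4-[(2S,3S)-6-acetoxy-4-bromo-3-(3,5-diacetoxyphenyl)-2,3-dihydro-1-benzofuran-2-yl]-1,2-phenylene diacetate | Brc1cc(OC(C)=O)cc2c1[C@H](c1cc(OC(C)=O)cc(OC(C)=O)c1)[C@@H](c1ccc(OC(C)=O)c(OC(C)=O)c1)O2 | intermediate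
14 | 4-ethenylphenyl acetate (4-acetoxystyrene) | CC(=O)Oc1ccc(C=C)cc1 | starting material
15 | scirpusin A hexaacetate | CC(=O)Oc1ccc(/C=C/c2cc(OC(C)=O)cc3c2[C@H](c2cc(OC(C)=O)cc(OC(C)=O)c2)[C@@H](c2ccc(OC(C)=O)c(OC(C)=O)c2)O3)cc1 | intermediate
16 | scirpusin A | Oc1ccc(/C=C/c2cc(O)cc3c2[C@H](c2cc(O)cc(O)c2)[C@@H](c2ccc(O)c(O)c2)O3)cc1 | target

**Step count**
Total steps: 10. Longest linear sequence: 10 steps (1 → 16).

**Steps most likely to fail**

Step 6. The diazo carbon carries an aryl ring with two ortho substituents, so N2 loss at the catalyst may be slow; azine formation or uncatalysed carbene chemistry could then take over, and facial discrimination in the catalyst pocket could be poor. The fallback sets out from 2 and 5 and comes back at 11.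
- Addition of 5 (2.2 equiv, THF, 0 °C; the first equivalent is spent on the phenol) to 2 should give the diol 3-bromo-2-[(3,5-dimethoxyphenyl)(hydroxy)methyl]-5-methoxyphenol F1.
- Sodium 4-methylbenzenesulfinate in aqueous formic acid should convert it, through the ortho-quinone methide, into the sulfone 3-bromo-2-[(3,5-dimethoxyphenyl)(4-methylbenzenesulfonyl)methyl]-5-methoxyphenol F2.
- Chloride 3 and tetrahydrothiophene (acetone, rt) should give the sulfonium salt 1-[(3,4-dimethoxyphenyl)methyl]thiolan-1-ium chloride F3.
- With Cs2CO3 in CH2Cl2, F2 loses sulfinate to form the ortho-quinone methide of ring A. The ylide from F3 adds to its methide carbon (C2–C3) and the phenoxide displaces tetrahydrothiophene (O1–C2). This known [4+1] annulation should give the racemic trans compound rac-(2S,3S)-4-bromo-2-(3,4-dimethoxyphenyl)-3-(3,5-dimethoxyphenyl)-6-methoxy-2,3-dihydro-1-benzofuran F4.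
- Preparative HPLC on a chiral stationary phase should deliver the (2S,3S) enantiomer, which is 11; the BBr3 treatment of step 7 carries it on to 12.

Step 5. Hydrazine may fail to add to a carbonyl carbon that is shielded by two ortho groups and twisted out of conjugation; on prolonged heating the hydrazone nitrogen could displace the neighbouring bromide. The fallback sets out from 4 and comes back at 8.
- I2 in aqueous NH3/THF should turn 4 into the nitrile 2-bromo-6-[(3,4-dimethoxyphenyl)methoxy]-4-methoxybenzonitrile F5, whose linear nitrile carbon is far less shielded.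
- Addition of 5 (CuBr cat., THF, reflux) and a quench with dry MeOH should give the N–H ketimine 1-{2-bromo-6-[(3,4-dimethoxyphenyl)methoxy]-4-methoxyphenyl}-1-(3,5-dimethoxyphenyl)methanimine F6.
- Transimination with N2H4 (AcOH cat., EtOH, 60 °C) runs through an iminium ion much more electrophilic than the ketone and should give 8 with loss of ammonia.

Step 9. Migratory insertion at the aryl–palladium centre flanked by the C3 aryl group may be slow, so that protodebromination and loss of acetyl groups on long heating compete. The fallback sets out from 13 and comes back at 15.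
- Stille coupling of 13 with tributyl(vinyl)stannane (Pd(PPh3)4, toluene, 100 °C) transfers only a small vinyl group and should give the styrene 4-[(2S,3S)-6-acetoxy-3-(3,5-diacetoxyphenyl)-4-ethenyl-2,3-dihydro-1-benzofuran-2-yl]-1,2-phenylene diacetate F7.
- Olefin cross-metathesis of F7 with an excess of 14 (second-generation Grubbs catalyst, CH2Cl2, 40 °C) should give the (E)-stilbene 15 with loss of ethene.

**Further compounds**
F1 | step 6 | 3-bromo-2-[(3,5-dimethoxyphenyl)(hydroxy)methyl]-5-methoxyphenol | COc1cc(O)c(C(O)c2cc(OC)cc(OC)c2)c(Br)c1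
F2 | step 6 | 3-bromo-2-[(3,5-dimethoxyphenyl)(4-methylbenzenesulfonyl)methyl]-5-methoxyphenol | COc1cc(O)c(C(c2cc(OC)cc(OC)c2)S(=O)(=O)c2ccc(C)cc2)c(Br)c1
F3 | step 6 | 1-[(3,4-dimethoxyphenyl)methyl]thiolan-1-ium chloride | COc1ccc(C[S+]2CCCC2)cc1OC.[Cl-]
F4 | step 6 | rac-(2S,3S)-4-bromo-2-(3,4-dimethoxyphenyl)-3-(3,5-dimethoxyphenyl)-6-methoxy-2,3-dihydro-1-benzofuran (racemate, both enantiomers written) | Brc1cc(OC)cc2c1[C@H](c1cc(OC)cc(OC)c1)[C@@H](c1ccc(OC)c(OC)c1)O2.Brc1cc(OC)cc2c1[C@@H](c1cc(OC)cc(OC)c1)[C@H](c1ccc(OC)c(OC)c1)O2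
F5 | step 5 | 2-bromo-6-[(3,4-dimethoxyphenyl)methoxy]-4-methoxybenzonitrile | COc1cc(Br)c(C#N)c(OCc2ccc(OC)c(OC)c2)c1
F6 | step 5 | 1-{2-bromo-6-[(3,4-dimethoxyphenyl)methoxy]-4-methoxyphenyl}-1-(3,5-dimethoxyphenyl)methanimine | COc1cc(Br)c(C(=N)c2cc(OC)cc(OC)c2)c(OCc2ccc(OC)c(OC)c2)c1
F7 | step 9 | 4-[(2S,3S)-6-acetoxy-3-(3,5-diacetoxyphenyl)-4-ethenyl-2,3-dihydro-1-benzofuran-2-yl]-1,2-phenylene diacetate | C=Cc1cc(OC(C)=O)cc2c1[C@H](c1cc(OC(C)=O)cc(OC(C)=O)c1)[C@@H](c1ccc(OC(C)=O)c(OC(C)=O)c1)O2
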